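**Plan**

1. Ring numbering used below: C1 = CH2 between CMe2 and the carbinol, C2 = CHOH, C3 = C(=CH2), C4, C5, C6 = ring CH=, C7 = C(CO2H), C8, C9 = CH(O-angelate), C10, C11 = CMe2. C1' is an extra carboxyl carbon on C1 that leaves as CO2.
2. Retrosynthesis, in order: free the acid from its tert-butyl ester; cut the ring bond C1–C2 (decarboxylative chromium-mediated alkyl addition to an enal); cut C6=C7 (cross-metathesis); cut the angelate C–O bond; cut C8–C9 (asymmetric 2-(alkoxycarbonyl)allylation).
3. Forward: 3,3-dimethylglutaric anhydride supplies C9–C10–C11(Me2)–C1–C1'. Allylation adds C8, C7 and the carboxyl carbon, angeloylation follows, cross-metathesis with 2-methylidenehex-5-en-1-ol adds C2–C6, and the single eleven-membered ring is closed last at C1–C2.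
4. Enabling feature: C1 is a neopentyl CH2 on the quaternary C11 (inert to SN2, no β-hydrogen on that side, so a good radical and alkylchromium site). C2 is the carbinol next to the C3 exocyclic methylene, i.e. the carbonyl carbon of a non-enolisable 2-alkylacrolein. The gem-dimethyl group and the C6=C7 olefin with C5 and C8 cis pre-organise the eleven-membered ring.
5. Stereochemistry: C9 (S) from the catalyst-controlled allylation; C2 (S) from the chiral ligand on chromium in the ring closure; C6=C7 (E) from the cross-metathesis; the Z-angelate is introduced intact.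

Key step: step 11

Remark (assumption): the sense of induction of the chiral chromium ligands in steps 4 and 11 is ligand-specific, so the ligand antipode that gives the drawn configuration is to be assigned on a model aldehyde. Compounds 1, 2, 6, 9, 12, 13 and 18 are taken as commercial.

**Route**

Step 1
Reactants: 1 3,3-dimethylglutaric anhydride; 2 2-(trimethylsilyl)ethanol
Product: 3 3,3-dimethyl-5-oxo-5-[2-(trimethylsilyl)ethoxy]pentanoic acid
Conditions: DMAP (10 mol %), Et3N, CH2Cl2, rt
Reagents that add atoms: 2-(trimethylsilyl)ethanol (compound 2), C[Si](C)(C)CCO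
Why: DMAP-catalysed alcoholysis of the symmetrical cyclic anhydride should give the half-ester with no regiochemical issue.

Step 2
Reactants: 3 half-ester acid
Product: 4 2-(trimethylsilyl)ethyl 5-hydroxy-3,3-dimethylpentanoate
Conditions: BH3·SMe2, THF, 0 °C to rt; MeOH quench; used crude
Reagents that add atoms: none
Why: Borane reduces the carboxylic acid chemoselectively in the presence of the ester (acyloxyborane pathway), and the crude hydroxy ester is oxidised at once to avoid δ-lactonisation.

Step 3
Reactants: 4 hydroxy ester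
Product: 5 2-(trimethylsilyl)ethyl 3,3-dimethyl-5-oxopentanoate
Conditions: TEMPO (10 mol %), PhI(OAc)2, CH2Cl2, rt
Reagents that add atoms: none
Why: Oxoammonium (TEMPO) oxidation of the primary alcohol should stop cleanly at the aldehyde, which carries no α-stereocentre.

Step 4
Reactants: 5 aldehyde; 6 tert-butyl 2-(bromomethyl)prop-2-enoate
Product: 8 1-tert-butyl 8-[2-(trimethylsilyl)ethyl] (4S)-4-hydroxy-6,6-dimethyl-2-methylideneoctanedioate, via trimethylsilyl ether 7 (not isolated)
Conditions: CrCl2 (10 mol %), chiral carbazole bis(oxazoline) ligand (12 mol %), Mn powder, TMSCl, DIPEA, THF, rt; then 1 M HCl, THF, 0 °C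
Reagents that add atoms: tert-butyl 2-(bromomethyl)prop-2-enoate (compound 6), C=C(CBr)C(=O)OC(C)(C)C
Why: In this catalytic asymmetric Nozaki–Hiyama–Kishi-type 2-(alkoxycarbonyl)allylation the allylchromium from 6 adds through a closed six-membered transition state on ligand-bound trivalent chromium, which sets C9 as S, and the bulky tert-butyl ester should keep the γ-hydroxy ester from lactonising.

Step 5
Reactants: 8 (S)-hydroxy diester; 9 angelic acid, (2Z)-2-methylbut-2-enoic acid
Product: 11 1-tert-butyl 8-[2-(trimethylsilyl)ethyl] (4S)-6,6-dimethyl-2-methylidene-4-{[(2Z)-2-methylbut-2-enoyl]oxy}octanedioate, via angelic 2,4,6-trichlorobenzoic mixed anhydride 10 (not isolated)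
Conditions: 9, 2,4,6-trichlorobenzoyl chloride, Et3N, toluene, rt; then 8, toluene, 80 °C (no DMAP)
Reagents that add atoms: angelic acid (compound 9), C/C=C(/C)C(=O)O
Why: Yamaguchi-type esterification through the mixed anhydride without a nucleophilic catalyst should acylate the secondary alcohol with retention at C9 and avoid the addition–elimination pathway that isomerises angelate to tiglate.

Step 6
Reactants: 12 prop-2-yn-1-ol; 13 but-3-en-1-ylmagnesium bromide
Product: 14 2-methylidenehex-5-en-1-ol
Conditions: 13 (2.5 equiv), CuI (10 mol %), THF/Et2O, 0 °C to rt; aq. NH4Cl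
Reagents that add atoms: but-3-en-1-ylmagnesium bromide (compound 13), C=CCC[Mg]Br
Why: Copper-catalysed, hydroxyl-directed carbomagnesiation of propargyl alcohol delivers the alkyl group to the internal alkyne carbon and should give the 2-substituted allyl alcohol on protonolysis.

Step 7
Reactants: 11 angelate acrylate; 14 2-methylidenehex-5-en-1-ol
Product: 15 1-tert-butyl 8-[2-(trimethylsilyl)ethyl] (2E,4S)-2-[4-(hydroxymethyl)pent-4-en-1-ylidene]-6,6-dimethyl-4-{[(2Z)-2-methylbut-2-enoyl]oxy}octanedioate
Conditions: second-generation Hoveyda–Grubbs catalyst (5 mol %), 14 (3 equiv), CH2Cl2, 40 °C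
Reagents that add atoms: 2-methylidenehex-5-en-1-ol (compound 14), C=CCCC(=C)CO
Why: Olefin cross-metathesis of the terminal vinyl group of 14 with the 2-substituted acrylate of 11 should give the trisubstituted enoate with the favoured E geometry (ester trans to the new chain), while the 1,1-disubstituted allylic-alcohol olefin and the angelate stay inert.

Step 8
Reactants: 15 cross-metathesis product
Product: 16 (5S,7E)-7-(tert-butoxycarbonyl)-11-(hydroxymethyl)-3,3-dimethyl-5-{[(2Z)-2-methylbut-2-enoyl]oxy}dodeca-7,11-dienoic acid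
Conditions: TBAF, THF, 0 °C to rt; cold 0.5 M HCl work-up
Reagents that add atoms: none
Why: Fluoride-induced β-elimination of the 2-(trimethylsilyl)ethyl ester frees the acid, while the tert-butyl ester and the angelate, which have no β-silyl group, should be untouched.

Step 9
Reactants: 16 hydroxy acid
Product: 17 (5S,7E)-7-(tert-butoxycarbonyl)-11-formyl-3,3-dimethyl-5-{[(2Z)-2-methylbut-2-enoyl]oxy}dodeca-7,11-dienoic acid
Conditions: TEMPO (10 mol %), PhI(OAc)2, CH2Cl2, rt
Reagents that add atoms: none
Why: Oxoammonium (TEMPO) oxidation of the primary allylic alcohol should give the 2-alkylacrolein without over-oxidation under anhydrous conditions and tolerates the free acid.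

Step 10
Reactants: 17 enal acid; 18 N-hydroxyphthalimide
Product: 19 1,3-dioxoisoindolin-2-yl ester of 17 (redox-active ester)
Conditions: DIC, DMAP (5 mol %), CH2Cl2, 0 °C to rt
Reagents that add atoms: N-hydroxyphthalimide (compound 18), ON1C(=O)c2ccccc2C1=O
Why: Carbodiimide (Steglich-type) coupling installs the redox-active ester on the only free carboxyl group, and the aldehyde is inert to these conditions.

Step 11
Reactants: 19 redox-active ester enal
Product: 22 tert-butyl (1E,6S,10S)-6-hydroxy-8,8-dimethyl-5-methylidene-10-{[(2Z)-2-methylbut-2-enoyl]oxy}cycloundec-1-ene-1-carboxylate, via primary alkyl radical 20 (not isolated), via alkylchromium dichloride 21 (not isolated)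
Conditions: CrCl2 (8 equiv), chiral oxazoline–sulfonamide ligand (8.8 equiv), Et3N, THF/MeCN, rt; 19 added by syringe pump over 12 h (final 2 mM); aqueous work-up
Reagents that add atoms: none
Why: Proposed new method: single-electron transfer from divalent chromium to the N-acyloxyphthalimide of 19 releases CO2 and phthalimide anion to give the neopentyl C1 radical 20, which a second CrCl2 captures to give the alkylchromium 21, and this adds 1,2 to the tethered 2-alkylacrolein carbonyl (C2). The closest known reactions are the intermolecular CrCl2-mediated decarboxylative addition of redox-active esters to aldehydes and Nozaki–Hiyama–Kishi macrocyclisations of alkenyl and allyl halides; the medium-ring intramolecular version with an alkyl radical precursor is the untested part. The eleven-membered carbocycle closes in the 11-exo-trig mode (C1 attacks the carbonyl carbon and the C=O bond stays outside the ring), helped by the gem-dimethyl group at C11 and by the C6=C7 olefin that holds C5 and C8 cis. C2 is the only new stereocentre and is set by the chiral oxazoline–sulfonamide ligand on trivalent chromium in the carbonyl-addition transition state (reagent control, ligand antipode chosen for the S carbinol), the remote C9 centre being expected to exert little bias. The step needs radical capture by chromium to outrun 6-exo or 7-endo addition to the C6=C7 enoate, and 1,2- rather than 1,4-addition to the enal; excess chromium at high substrate dilution, the absence of β-hydrogens in 21 (C11 is quaternary) and the non-enolisable α-branched enal should secure this, and silyl chloride is left out to spare the enal from reduction by chromium.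

Step 12
Reactants: 22 macrocyclic tert-butyl ester
Product: 24 (1E,6S,10S)-6-hydroxy-8,8-dimethyl-5-methylidene-10-{[(2Z)-2-methylbut-2-enoyl]oxy}cycloundec-1-ene-1-carboxylic acid (target), via bis(trimethylsilyl) derivative 23 (not isolated)
Conditions: TMSOTf, 2,6-lutidine, CH2Cl2, 0 °C; then aq. citric acid, THF, rt
Reagents that add atoms: none
Why: Silyl-triflate-mediated cleavage of the tert-butyl ester (O-silylation, loss of isobutene) with transient silylation of the C2 hydroxyl, then mild hydrolysis of both silyl groups, should release the acid without strong protic acid on the allylic alcohol or the angelate and touches no stereocentre.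

**Compound list**

1 | 3,3-dimethylglutaric anhydride (4,4-dimethyloxane-2,6-dione) | O=C1CC(C)(C)CC(=O)O1 | starting material
2 | 2-(trimethylsilyl)ethanol | C[Si](C)(C)CCO | starting material
3 | 3,3-dimethyl-5-oxo-5-[2-(trimethylsilyl)ethoxy]pentanoic acid | OC(=O)CC(C)(C)CC(=O)OCC[Si](C)(C)C | intermediate
4 | 2-(trimethylsilyl)ethyl 5-hydroxy-3,3-dimethylpentanoate | OCCC(C)(C)CC(=O)OCC[Si](C)(C)C | intermediate
5 | 2-(trimethylsilyl)ethyl 3,3-dimethyl-5-oxopentanoate | O=CCC(C)(C)CC(=O)OCC[Si](C)(C)C | intermediate
6 | tert-butyl 2-(bromomethyl)prop-2-enoate | C=C(CBr)C(=O)OC(C)(C)C | starting material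
7 | trimethylsilyl ether of 8 (not isolated) | C=C(C(=O)OC(C)(C)C)C[C@@H](O[Si](C)(C)C)CC(C)(C)CC(=O)OCC[Si](C)(C)C | intermediate
8 | 1-tert-butyl 8-[2-(trimethylsilyl)ethyl] (4S)-4-hydroxy-6,6-dimethyl-2-methylideneoctanedioate | C=C(C(=O)OC(C)(C)C)C[C@@H](O)CC(C)(C)CC(=O)OCC[Si](C)(C)C | intermediate
9 | angelic acid, (2Z)-2-methylbut-2-enoic acid | C/C=C(/C)C(=O)O | starting material
10 | angelic 2,4,6-trichlorobenzoic mixed anhydride (not isolated) | C/C=C(/C)C(=O)OC(=O)c1c(Cl)cc(Cl)cc1Cl | intermediate
11 | 1-tert-butyl 8-[2-(trimethylsilyl)ethyl] (4S)-6,6-dimethyl-2-methylidene-4-{[(2Z)-2-methylbut-2-enoyl]oxy}octanedioate | C=C(C(=O)OC(C)(C)C)C[C@@H](OC(=O)/C(C)=C\C)CC(C)(C)CC(=O)OCC[Si](C)(C)C | intermediate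
12 | prop-2-yn-1-ol | C#CCO | starting material
13 | but-3-en-1-ylmagnesium bromide | C=CCC[Mg]Br | starting material
14 | 2-methylidenehex-5-en-1-ol | C=CCCC(=C)CO | intermediate
15 | 1-tert-butyl 8-[2-(trimethylsilyl)ethyl] (2E,4S)-2-[4-(hydroxymethyl)pent-4-en-1-ylidene]-6,6-dimethyl-4-{[(2Z)-2-methylbut-2-enoyl]oxy}octanedioate | OCC(=C)CC/C=C(/C(=O)OC(C)(C)C)C[C@@H](OC(=O)/C(C)=C\C)CC(C)(C)CC(=O)OCC[Si](C)(C)C | intermediate
16 | (5S,7E)-7-(tert-butoxycarbonyl)-11-(hydroxymethyl)-3,3-dimethyl-5-{[(2Z)-2-methylbut-2-enoyl]oxy}dodeca-7,11-dienoic acid | OCC(=C)CC/C=C(/C(=O)OC(C)(C)C)C[C@@H](OC(=O)/C(C)=C\C)CC(C)(C)CC(=O)O | intermediate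
17 | (5S,7E)-7-(tert-butoxycarbonyl)-11-formyl-3,3-dimethyl-5-{[(2Z)-2-methylbut-2-enoyl]oxy}dodeca-7,11-dienoic acid | O=CC(=C)CC/C=C(/C(=O)OC(C)(C)C)C[C@@H](OC(=O)/C(C)=C\C)CC(C)(C)CC(=O)O | intermediate
18 | N-hydroxyphthalimide | ON1C(=O)c2ccccc2C1=O | starting material
19 | 1,3-dioxoisoindolin-2-yl ester of 17 (redox-active ester) | O=CC(=C)CC/C=C(/C(=O)OC(C)(C)C)C[C@@H](OC(=O)/C(C)=C\C)CC(C)(C)CC(=O)ON1C(=O)c2ccccc2C1=O | intermediate
20 | primary C1 alkyl radical from 19 (not isolated) | O=CC(=C)CC/C=C(/C(=O)OC(C)(C)C)C[C@@H](OC(=O)/C(C)=C\C)CC(C)(C)[CH2] | intermediate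
21 | C1 alkylchromium dichloride (not isolated; same spatial arrangement at the angelate-bearing carbon) | O=CC(=C)CC/C=C(/C(=O)OC(C)(C)C)C[C@@H](OC(=O)/C(C)=C\C)CC(C)(C)C[Cr](Cl)Cl | intermediate
22 | tert-butyl (1E,6S,10S)-6-hydroxy-8,8-dimethyl-5-methylidene-10-{[(2Z)-2-methylbut-2-enoyl]oxy}cycloundec-1-ene-1-carboxylate | C=C1CC/C=C(/C(=O)OC(C)(C)C)C[C@@H](OC(=O)/C(C)=C\C)CC(C)(C)C[C@@H]1O | intermediate
23 | trimethylsilyl ester and trimethylsilyl ether of 24 (not isolated) | C=C1CC/C=C(/C(=O)O[Si](C)(C)C)C[C@@H](OC(=O)/C(C)=C\C)CC(C)(C)C[C@@H]1O[Si](C)(C)C | intermediate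
24 | (1E,6S,10S)-6-hydroxy-8,8-dimethyl-5-methylidene-10-{[(2Z)-2-methylbut-2-enoyl]oxy}cycloundec-1-ene-1-carboxylic acid | C=C1CC/C=C(/C(=O)O)C[C@@H](OC(=O)/C(C)=C\C)CC(C)(C)C[C@@H]1O | target

**Step count and risks**

Total step count: 12. Longest linear sequence: 11 steps (steps 1–5 and 7–12, from 3,3-dimethylglutaric anhydride); step 6 is a one-step side branch.

Steps most likely to fail:

Step 11 (Proposed new method). What may go wrong: protonation or hydrogen-atom quench of the C1 radical or alkylchromium before ring closure, radical cyclisation onto the C6=C7 enoate, reduction of the enal by divalent chromium, or poor facial selectivity at C2. Fallback with known chemistry, closing the ring at C2–C3 instead; it sets out from 11 and comes back at 22. Commercial hex-5-en-1-yne is hydroiodinated (NaI, TMSCl, H2O, MeCN) to 2-iodohexa-1,5-diene F1. Cross-metathesis of 11 with F1 should give the vinyl iodide diester F2, and TBAF frees the vinyl iodide acid F3. BH3·SMe2 reduces this to the primary alcohol F4, and TEMPO/PhI(OAc)2 gives the aldehyde F5, in which the former carboxyl carbon is kept and becomes C2. A Nozaki–Hiyama–Kishi macrocyclisation (CrCl2, NiCl2 cat., chiral oxazoline–sulfonamide ligand, MeCN/THF, high dilution) through the alkenylchromium dichloride F6 should then form the C2–C3 bond and give 22.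

Step 7. What may go wrong: slow turnover of the hindered 1,1-disubstituted acrylate, so that the partner homodimerises and the catalyst decays, or incomplete E selectivity. Fallback that moves the metathesis from the cross to the ring-closing mode; it sets out from 11 and 14 and comes back at 22. TBAF converts 11 into the carboxylic acid F7, and DIC with 18 gives the N-acyloxyphthalimide F8. MnO2 oxidises 14 to 2-methylidenehex-5-enal F9. The intermolecular CrCl2-mediated decarboxylative addition of F8 to F9 (the bimolecular, known form of step 11, same chiral ligand), through the primary alkyl radical F10 and the alkylchromium dichloride F11, should give the acyclic diene carbinol F12. Ring-closing metathesis (second-generation Grubbs catalyst, toluene, 80 °C, high dilution) between the vinyl group and the acrylate methylidene should then close the ring at C6=C7, with C5 and C8 cis as the ring is expected to favour, to give 22.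

Step 5. What may go wrong: Z-to-E isomerisation of the angeloyl unit during acyl transfer, and thermal lactonisation of the γ-hydroxy tert-butyl ester with loss of tert-butanol at 80 °C. Fallback by substitution at carbon instead of acyl transfer; it sets out from 5 and comes back at 11. Step 4 is run with the enantiomeric ligand to give, through the trimethylsilyl ether F13, the (R)-alcohol F14. Mitsunobu esterification with 9 (PPh3, DIAD, toluene, 0 °C to rt) should then invert C9 to the (S)-angelate 11 at low temperature and without any activated angeloyl electrophile.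

Further compounds
F1 | step 11 | 2-iodohexa-1,5-diene | C=CCCC(I)=C
F2 | step 11 | vinyl iodide diester (cross-metathesis product of 11 and F1) | C=C(I)CC/C=C(/C(=O)OC(C)(C)C)C[C@@H](OC(=O)/C(C)=C\C)CC(C)(C)CC(=O)OCC[Si](C)(C)C
F3 | step 11 | vinyl iodide acid | C=C(I)CC/C=C(/C(=O)OC(C)(C)C)C[C@@H](OC(=O)/C(C)=C\C)CC(C)(C)CC(=O)O
F4 | step 11 | vinyl iodide primary alcohol | C=C(I)CC/C=C(/C(=O)OC(C)(C)C)C[C@@H](OC(=O)/C(C)=C\C)CC(C)(C)CCO
F5 | step 11 | vinyl iodide aldehyde | C=C(I)CC/C=C(/C(=O)OC(C)(C)C)C[C@@H](OC(=O)/C(C)=C\C)CC(C)(C)CC=O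
F6 | step 11 | alkenylchromium dichloride from F5 | C=C([Cr](Cl)Cl)CC/C=C(/C(=O)OC(C)(C)C)C[C@@H](OC(=O)/C(C)=C\C)CC(C)(C)CC=O
F7 | step 7 | carboxylic acid from 11 | C=C(C(=O)OC(C)(C)C)C[C@@H](OC(=O)/C(C)=C\C)CC(C)(C)CC(=O)O
F8 | step 7 | N-acyloxyphthalimide of F7 | C=C(C(=O)OC(C)(C)C)C[C@@H](OC(=O)/C(C)=C\C)CC(C)(C)CC(=O)ON1C(=O)c2ccccc2C1=O
F9 | step 7 | 2-methylidenehex-5-enal | C=CCCC(=C)C=O
F10 | step 7 | primary alkyl radical from F8 | C=C(C(=O)OC(C)(C)C)C[C@@H](OC(=O)/C(C)=C\C)CC(C)(C)[CH2]
F11 | step 7 | alkylchromium dichloride from F10 | C=C(C(=O)OC(C)(C)C)C[C@@H](OC(=O)/C(C)=C\C)CC(C)(C)C[Cr](Cl)Cl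
F12 | step 7 | acyclic diene carbinol | C=C(CCC=C)[C@@H](O)CC(C)(C)C[C@H](OC(=O)/C(C)=C\C)CC(=C)C(=O)OC(C)(C)C
F13 | step 5 | trimethylsilyl ether of the (R)-alcohol | C=C(C(=O)OC(C)(C)C)C[C@H](O[Si](C)(C)C)CC(C)(C)CC(=O)OCC[Si](C)(C)C
F14 | step 5 | (R)-alcohol, enantiomer of 8 | C=C(C(=O)OC(C)(C)C)C[C@H](O)CC(C)(C)CC(=O)OCC[Si](C)(C)C
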